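The route rests on cutting the gem-dimethylcyclobutane (C1′, C9′, C10′, C11′), whose CMe2 carbon C11′ lies across the ring from the ester-bearing C9′, back to a bicyclo[1.1.0]butane with a C9′–C11′ central bond. In one flask a chiral dirhodium carbene at C9′ closes that bicycle onto the tethered C11′=C1′ alkene and a methylcopper reagent opens it at C11′, giving the trans cyclobutane ester with C1′ set by the catalyst. The precursor is an acyclic (E)-2-diazo-4-methylhept-4-enoate carrying a silyl ether at C3′. The cyclohexene and nine-membered rings follow from a Diels–Alder reaction of methyl trans-communate, lactone alkylation and β-keto ester cyclisation.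

Key step: step 6

Locants: C1′–C11′ are the caryophyllane ring carbons (C12′ = carboxyl carbon on C4′, C13′ = exocyclic CH2 on C8′); unprimed C1–C20 are the labdane carbons (C11–C15 side chain, C17 exocyclic CH2, C19 carboxyl).
Assumption: the Rh2(NTTL)4 enantiomer that gives the C1′ configuration drawn is chosen by trial; 15 and 17 are taken as purchasable.

Step 1
Reactants: 1 3-[(tert-butyldimethylsilyl)oxy]propanal; 2 ethyl 2-(triphenylphosphoranylidene)propanoate
Product: 3 ethyl (E)-5-[(tert-butyldimethylsilyl)oxy]-2-methylpent-2-enoate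
Conditions: CH2Cl2, rt
Reagents that add atoms: none
Why: Wittig olefination with a stabilised ylide should give the E-enoate and puts the methyl group on the alkene carbon that becomes C11′ (methyl-metalation of a terminal alkynol would put it on C1′ instead).

Step 2
Reactants: 3 ethyl (E)-5-[(tert-butyldimethylsilyl)oxy]-2-methylpent-2-enoate
Product: 4 (E)-5-[(tert-butyldimethylsilyl)oxy]-2-methylpent-2-en-1-ol
Conditions: i-Bu2AlH, CH2Cl2, −78 °C; aq. KNaC4H4O6
Reagents that add atoms: none
Why: 1,2-reduction of the enoate by the aluminium hydride stops at the allylic alcohol and leaves the silyl ether and the E-alkene untouched.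

Step 3
Reactants: 4 (E)-5-[(tert-butyldimethylsilyl)oxy]-2-methylpent-2-en-1-ol
Product: 5 (E)-1-bromo-5-[(tert-butyldimethylsilyl)oxy]-2-methylpent-2-ene
Conditions: CBr4, PPh3, CH2Cl2, 0 °C
Reagents that add atoms: carbon tetrabromide BrC(Br)(Br)Br
Why: Appel bromination, in which bromide displaces the primary oxyphosphonium group by SN2 at 0 °C without allylic transposition.

Step 4
Reactants: 5 (E)-1-bromo-5-[(tert-butyldimethylsilyl)oxy]-2-methylpent-2-ene; 6 tert-butyl acetoacetate
Product: 7 tert-butyl (E)-2-acetyl-7-[(tert-butyldimethylsilyl)oxy]-4-methylhept-4-enoate (racemic)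
Conditions: 6 (2 equiv), NaH, THF, 0 °C; then 5, 0 °C → rt
Reagents that add atoms: none
Why: Acetoacetic ester alkylation, in which the sodium enolate displaces the primary allylic bromide by SN2 and the excess of 6 suppresses dialkylation.

Step 5
Reactants: 7 tert-butyl (E)-2-acetyl-7-[(tert-butyldimethylsilyl)oxy]-4-methylhept-4-enoate
Product: 8 tert-butyl (E)-2-diazo-4-methyl-7-[(tert-butyldimethylsilyl)oxy]hept-4-enoate
Conditions: 4-acetamidobenzenesulfonyl azide, DBU, MeCN, 0 °C → rt
Reagents that add atoms: 4-acetamidobenzenesulfonyl azide CC(=O)Nc1ccc(cc1)S(=O)(=O)N=[N+]=[N-]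
Why: Regitz deacylative diazo transfer, in which the enolate of 7 takes the diazo group from the sulfonyl azide and the acetyl group leaves as the N-acetylsulfonamide.

Step 6
Reactants: 8 tert-butyl (E)-2-diazo-4-methyl-7-[(tert-butyldimethylsilyl)oxy]hept-4-enoate; 9 methylmagnesium bromide
Product: 12 tert-butyl (1S,2R)-2-{2-[(tert-butyldimethylsilyl)oxy]ethyl}-3,3-dimethylcyclobutane-1-carboxylate (trans), via bicyclobutane ester 10 (not isolated), via cis cyclobutane ester 11 (not isolated)
Conditions: Rh2(NTTL)4 (dirhodium tetrakis[N-naphthaloyl-tert-leucinate], 1 mol %; the antipode that gives (1S,2R)-12), toluene, −78 °C, slow addition of 8; then CuBr·SMe2 (0.3 equiv), PBu3, 9 (3 equiv), THF, −78 → −20 °C; then t-BuOH, KOt-Bu (0.3 equiv), rt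
Reagents that add atoms: none
Why: Proposed new method: the dirhodium carbene formed at C9′ by loss of N2 adds to the tethered C11′=C1′ alkene (bonds C9′–C11′ and C9′–C1′), and the methylcopper species made from 9 then attacks the methyl-bearing bridgehead C11′ at the rear of the strained central bond, leaving a C9′ ester enolate that is protonated; the closest known reaction type is the enantioselective dirhodium-catalysed bicyclobutanation of 2-diazo-5-arylpent-4-enoates with copper-catalysed Grignard homoconjugate addition at an unsubstituted bridgehead, together with cuprate additions to bridgehead-alkylated sulfonyl bicyclobutanes. Both three-membered rings of 10 close in one concerted [2+1] carbene addition across the alkene three atoms away, and the cyclobutane of 12 results when the central C9′–C11′ bond is cleaved by SN2-like attack with inversion at C11′. C1′ is set by the chiral carboxylate ligands, which decide the alkene face met by the carbene; C9′ is set under thermodynamic control, because tert-butoxide equilibrates the kinetically protonated cis ester 11 to the trans ester 12. C11′ becomes a non-stereogenic CMe2 carbon and needs no control. The step needs cyclopropanation to outrun 1,2-hydride shift (helped by the electron-rich trisubstituted alkene, the bulky ligands and −78 °C) and needs attack at C11′ and not at C9′ (the ester polarises the central bond towards the homoconjugate position). The E-alkene holds the C2′ and C3′ hydrogens out of reach of the carbene and places the side chain exo on C1′, away from the incoming cuprate.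

Step 7
Reactants: 12 tert-butyl (1S,2R)-2-{2-[(tert-butyldimethylsilyl)oxy]ethyl}-3,3-dimethylcyclobutane-1-carboxylate
Product: 13 tert-butyl (1S,2R)-2-(2-hydroxyethyl)-3,3-dimethylcyclobutane-1-carboxylate
Conditions: Bu4NF, THF, 0 °C → rt
Reagents that add atoms: none
Why: Fluoride-induced desilylation, to which the tert-butyl ester is inert and under which C9′ stays in its thermodynamic trans arrangement.

Step 8
Reactants: 13 tert-butyl (1S,2R)-2-(2-hydroxyethyl)-3,3-dimethylcyclobutane-1-carboxylate
Product: 14 tert-butyl (1S,2R)-2-(2-iodoethyl)-3,3-dimethylcyclobutane-1-carboxylate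
Conditions: I2, PPh3, imidazole, CH2Cl2, 0 °C → rt
Reagents that add atoms: iodine II
Why: Appel-type iodination by SN2 at the unhindered primary C3′ under imidazole buffering.

Step 9
Reactants: 15 trans-communic acid
Product: 16 methyl trans-communate
Conditions: MeI, K2CO3, DMF, rt
Reagents that add atoms: iodomethane CI
Why: SN2 O-methylation of the carboxylate, the standard esterification for the hindered axial C19 acid.

Step 10
Reactants: 16 methyl trans-communate; 17 (5S)-5-[(1S,2R,5S)-menthyloxy]furan-2(5H)-one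
Product: 18 endo menthyloxy lactone cycloadduct (new bonds C12–C4′ and C15–C5′)
Conditions: toluene, BHT (cat.), 110 °C, sealed tube
Reagents that add atoms: none
Why: Thermal Diels–Alder reaction in which the unsubstituted diene terminus C15 should bond to the butenolide β-carbon C5′ (the C12 alkyl group directing more strongly than the C13 methyl), the lactone sits endo so that C11, C12′ and C6′ end up cis, and addition anti to the menthyloxy group fixes C12 and C5′ (and provisional C4′) absolutely, whatever the remote labdane centres prefer.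

Step 11
Reactants: 18 endo menthyloxy lactone cycloadduct
Product: 21 cis-fused γ-lactone C12′(=O)–O–C6′H2, via sodium formyl carboxylate 19 (not isolated), via hydroxy acid 20 (not isolated)
Conditions: NaBH4, aq. NaOH, MeOH–THF, 0 °C → rt; then 2 M HCl, rt
Reagents that add atoms: none
Why: Hydroxide opens the pseudo-ester to the C6′ aldehyde and menthol, borohydride reduces the aldehyde as it forms (before C5′ can epimerise), and acidification closes the cis γ-hydroxy acid to the lactone while the hindered C19 ester survives.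

Step 12
Reactants: 21 cis-fused γ-lactone; 14 tert-butyl (1S,2R)-2-(2-iodoethyl)-3,3-dimethylcyclobutane-1-carboxylate
Product: 22 C4′-alkylated lactone (new bond C3′–C4′)
Conditions: LiN(i-Pr)2, THF, −78 °C; then 14, DMPU, −78 → −20 °C
Reagents that add atoms: none
Why: Lactone enolate alkylation with a primary iodide, in which the electrophile should enter on the convex face of the cis-fused bicycle, anti to C15 and to the C11 chain, so that quaternary C4′ is set with C3′ trans to C6′ and C11.

Step 13
Reactants: 22 C4′-alkylated lactone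
Product: 24 C6′-hydroxy C12′-methyl ester, via potassium carboxylate 23 (not isolated)
Conditions: KOH, MeOH–THF–H2O, 50 °C; CO2 to pH 8, evaporate; MeI, DMF, 0 °C → rt
Reagents that add atoms: potassium hydroxide [K+].[OH-]; iodomethane CI
Why: Saponification of the lactone and SN2 O-methylation of the carboxylate salt give the open hydroxy ester (tert-butyl and C19 esters are too hindered to hydrolyse), which is used at once because it can relactonise.

Step 14
Reactants: 24 C6′-hydroxy C12′-methyl ester
Product: 25 C6′ iodide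
Conditions: I2, PPh3, imidazole, CH2Cl2, 0 °C → rt
Reagents that add atoms: iodine II
Why: Appel-type iodination of the primary C6′ alcohol under buffered, non-basic conditions that do not trigger lactonisation.

Step 15
Reactants: 25 C6′ iodide
Product: 27 C8′ carboxylic acid, via trimethylsilyl ester 26 (not isolated)
Conditions: Me3SiOTf, 2,6-lutidine, CH2Cl2, 0 °C; then pH 4 buffer
Reagents that add atoms: none
Why: Silyl triflate-mediated cleavage of the tert-butyl ester (loss of isobutene) under lutidine buffering spares the methyl esters, the iodide and the acid-sensitive exocyclic alkenes, and the silyl ester hydrolyses on work-up.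

Step 16
Reactants: 27 C8′ carboxylic acid; 28 potassium methyl malonate
Product: 30 β-keto ester (C8′ ketone; C7′H2; methyl ester), via acyl imidazole 29 (not isolated)
Conditions: carbonyldiimidazole, THF, rt; then 28, MgCl2, Et3N, MeCN, rt → 40 °C
Reagents that add atoms: none
Why: Decarboxylative Claisen condensation of the acyl imidazole with the magnesium enolate of the malonate half-ester, mild enough to tolerate the primary iodide.

Step 17
Reactants: 30 β-keto ester
Product: 31 cyclised β-keto ester (nine-membered ring closed by C6′–C7′; C7′ epimers)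
Conditions: Cs2CO3, MeCN, 0.002 M (syringe pump), 50 °C
Reagents that add atoms: none
Why: Intramolecular C-alkylation of the stabilised β-keto ester enolate (9-exo-tet) at high dilution, helped by the trans-cyclobutane and the cyclohexene, which restrict the chain, and by the iodide leaving group, which favours C- over O-alkylation.

Step 18
Reactants: 31 cyclised β-keto ester
Product: 33 keto diacid (C8′ ketone; 12′,19-dioic acid), via β-keto triacid 32 (not isolated)
Conditions: EtSNa, DMF, 100 °C; then 1 M HCl, 40 °C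
Reagents that add atoms: none
Why: Thiolate SN2 demethylation cleaves all three methyl esters regardless of hindrance at the acyl carbons, the β-keto acid loses CO2 on acidification, and the basic medium leaves C9′ in the more stable trans ring fusion.

Step 19
Reactants: 33 keto diacid
Product: 34 CNP0330729.1
Conditions: Ph3PCH3Br (8 equiv), KOt-Bu (7.5 equiv), THF–DMSO, rt → 50 °C; then aq. citric acid
Reagents that add atoms: methyltriphenylphosphonium bromide C[P+](c1ccccc1)(c1ccccc1)c1ccccc1.[Br-]
Why: Wittig methylenation of the C8′ ketone with excess ylide (two equivalents are consumed by the carboxylic acids) installs the exocyclic methylene, and C9′ stays trans because that is its thermodynamic configuration.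

Compound list
1 | 3-[(tert-butyldimethylsilyl)oxy]propanal | O=CCCO[Si](C)(C)C(C)(C)C | starting material
2 | ethyl 2-(triphenylphosphoranylidene)propanoate | CCOC(=O)C(C)=P(c1ccccc1)(c1ccccc1)c1ccccc1 | starting material
3 | ethyl (E)-5-[(tert-butyldimethylsilyl)oxy]-2-methylpent-2-enoate | CCOC(=O)/C(C)=C/CCO[Si](C)(C)C(C)(C)C | intermediate
4 | (E)-5-[(tert-butyldimethylsilyl)oxy]-2-methylpent-2-en-1-ol | OC/C(C)=C/CCO[Si](C)(C)C(C)(C)C | intermediate
5 | (E)-1-bromo-5-[(tert-butyldimethylsilyl)oxy]-2-methylpent-2-ene | BrC/C(C)=C/CCO[Si](C)(C)C(C)(C)C | intermediate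
6 | tert-butyl acetoacetate | CC(=O)CC(=O)OC(C)(C)C | starting material
7 | tert-butyl (E)-2-acetyl-7-[(tert-butyldimethylsilyl)oxy]-4-methylhept-4-enoate, racemic at C2 | CC(=O)C(C/C(C)=C/CCO[Si](C)(C)C(C)(C)C)C(=O)OC(C)(C)C | intermediate
8 | tert-butyl (E)-2-diazo-4-methyl-7-[(tert-butyldimethylsilyl)oxy]hept-4-enoate | CC(C)(C)OC(=O)C(=[N+]=[N-])C/C(C)=C/CCO[Si](C)(C)C(C)(C)C | intermediate
9 | methylmagnesium bromide | C[Mg]Br | starting material
10 | tert-butyl (1S,2S,3S)-2-{2-[(tert-butyldimethylsilyl)oxy]ethyl}-3-methylbicyclo[1.1.0]butane-1-carboxylate, side chain exo | CC(C)(C)OC(=O)[C@]12C[C@@]1(C)[C@@H]2CCO[Si](C)(C)C(C)(C)C | intermediate (not isolated)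
11 | tert-butyl (1R,2R)-2-{2-[(tert-butyldimethylsilyl)oxy]ethyl}-3,3-dimethylcyclobutane-1-carboxylate, cis | CC(C)(C)[Si](C)(C)OCC[C@@H]1[C@H](C(=O)OC(C)(C)C)CC1(C)C | intermediate (not isolated)
12 | tert-butyl (1S,2R)-2-{2-[(tert-butyldimethylsilyl)oxy]ethyl}-3,3-dimethylcyclobutane-1-carboxylate, trans | CC(C)(C)[Si](C)(C)OCC[C@@H]1[C@@H](C(=O)OC(C)(C)C)CC1(C)C | intermediate
13 | tert-butyl (1S,2R)-2-(2-hydroxyethyl)-3,3-dimethylcyclobutane-1-carboxylate | OCC[C@@H]1[C@@H](C(=O)OC(C)(C)C)CC1(C)C | intermediate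
14 | tert-butyl (1S,2R)-2-(2-iodoethyl)-3,3-dimethylcyclobutane-1-carboxylate | ICC[C@@H]1[C@@H](C(=O)OC(C)(C)C)CC1(C)C | intermediate
15 | trans-communic acid, (12E)-labda-8(17),12,14-trien-19-oic acid | C=C/C(C)=C/C[C@H]1C(=C)CC[C@@H]2[C@]1(C)CCC[C@]2(C)C(=O)O | starting material
16 | methyl trans-communate | C=C/C(C)=C/C[C@H]1C(=C)CC[C@@H]2[C@]1(C)CCC[C@]2(C)C(=O)OC | intermediate
17 | (5S)-5-{[(1S,2R,5S)-5-methyl-2-(propan-2-yl)cyclohexyl]oxy}furan-2(5H)-one, the d-menthyloxy butenolide | C[C@H]1CC[C@@H]([C@H](C1)O[C@@H]1C=CC(=O)O1)C(C)C | starting material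
18 | endo cycloadduct: cyclohexene C12–C13(Me)=C14–C15–C5′–C4′ cis-fused at C4′–C5′ to the lactone C12′(=O)–O–C6′H(O-menthyl); H12, H4′, H5′ on one face; menthyloxy trans to C15 on the lactone; C12 and C5′ as in 34; C19 methyl ester | O=C1O[C@H](O[C@H]2C[C@@H](C)CC[C@@H]2C(C)C)[C@H]2CC=C(C)[C@@H](C[C@H]3C(=C)CC[C@@H]4[C@]3(C)CCC[C@]4(C)C(=O)OC)[C@@H]12 | intermediate
19 | sodium carboxylate of the ring-opened adduct: C5′ formyl, C4′ carboxylate cis to it | O=C[C@H]1CC=C(C)[C@@H](C[C@H]2C(=C)CC[C@@H]3[C@]2(C)CCC[C@]3(C)C(=O)OC)[C@H]1C(=O)[O-].[Na+] | intermediate (not isolated)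
20 | hydroxy acid: C5′ hydroxymethyl, C4′ carboxylic acid cis to it | OC[C@H]1CC=C(C)[C@@H](C[C@H]2C(=C)CC[C@@H]3[C@]2(C)CCC[C@]3(C)C(=O)OC)[C@H]1C(=O)O | intermediate (not isolated)
21 | γ-lactone C12′(=O)–O–C6′H2 cis-fused at C4′–C5′ of the cyclohexene; C11 chain cis to the lactone; C19 methyl ester | O=C1OC[C@H]2CC=C(C)[C@@H](C[C@H]3C(=C)CC[C@@H]4[C@]3(C)CCC[C@]4(C)C(=O)OC)[C@@H]12 | intermediate
22 | lactone 21 alkylated at C4′ by the 2-(cyclobutyl)ethyl unit of 14 (C3′ trans to C6′ and C11); tert-butyl ester on C9′ | O=C1OC[C@H]2CC=C(C)[C@@H](C[C@H]3C(=C)CC[C@@H]4[C@]3(C)CCC[C@]4(C)C(=O)OC)[C@@]12CC[C@@H]1[C@@H](C(=O)OC(C)(C)C)CC1(C)C | intermediate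
23 | potassium C12′ carboxylate of the opened lactone, C6′ hydroxyl free | OC[C@H]1CC=C(C)[C@@H](C[C@H]2C(=C)CC[C@@H]3[C@]2(C)CCC[C@]3(C)C(=O)OC)[C@]1(C(=O)[O-])CC[C@@H]1[C@@H](C(=O)OC(C)(C)C)CC1(C)C.[K+] | intermediate (not isolated)
24 | hydroxy triester: C6′H2OH, methyl esters at C12′ and C19, tert-butyl ester at C8′ | OC[C@H]1CC=C(C)[C@@H](C[C@H]2C(=C)CC[C@@H]3[C@]2(C)CCC[C@]3(C)C(=O)OC)[C@]1(C(=O)OC)CC[C@@H]1[C@@H](C(=O)OC(C)(C)C)CC1(C)C | intermediate
25 | iodo triester: C6′H2I, otherwise as 24 | IC[C@H]1CC=C(C)[C@@H](C[C@H]2C(=C)CC[C@@H]3[C@]2(C)CCC[C@]3(C)C(=O)OC)[C@]1(C(=O)OC)CC[C@@H]1[C@@H](C(=O)OC(C)(C)C)CC1(C)C | intermediate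
26 | trimethylsilyl ester at C8′, otherwise as 25 | IC[C@H]1CC=C(C)[C@@H](C[C@H]2C(=C)CC[C@@H]3[C@]2(C)CCC[C@]3(C)C(=O)OC)[C@]1(C(=O)OC)CC[C@@H]1[C@@H](C(=O)O[Si](C)(C)C)CC1(C)C | intermediate (not isolated)
27 | C8′ carboxylic acid, otherwise as 25 | IC[C@H]1CC=C(C)[C@@H](C[C@H]2C(=C)CC[C@@H]3[C@]2(C)CCC[C@]3(C)C(=O)OC)[C@]1(C(=O)OC)CC[C@@H]1[C@@H](C(=O)O)CC1(C)C | intermediate
28 | potassium methyl malonate | COC(=O)CC(=O)[O-].[K+] | starting material
29 | C8′ acyl imidazole, otherwise as 27 | IC[C@H]1CC=C(C)[C@@H](C[C@H]2C(=C)CC[C@@H]3[C@]2(C)CCC[C@]3(C)C(=O)OC)[C@]1(C(=O)OC)CC[C@@H]1[C@@H](C(=O)n2ccnc2)CC1(C)C | intermediate (not isolated)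
30 | β-keto ester: C9′–C8′(=O)–C7′H2–CO2Me, C6′H2I, methyl esters at C12′ and C19 | IC[C@H]1CC=C(C)[C@@H](C[C@H]2C(=C)CC[C@@H]3[C@]2(C)CCC[C@]3(C)C(=O)OC)[C@]1(C(=O)OC)CC[C@@H]1[C@@H](C(=O)CC(=O)OC)CC1(C)C | intermediate
31 | cyclised β-keto ester: nine-membered ring C1′–C9′ closed, C8′ ketone, CO2Me on C7′ (epimers), methyl esters at C12′ and C19 | O=C1C(C(=O)OC)C[C@H]2CC=C(C)[C@@H](C[C@H]3C(=C)CC[C@@H]4[C@]3(C)CCC[C@]4(C)C(=O)OC)[C@]2(C(=O)OC)CC[C@@H]2[C@@H]1CC2(C)C | intermediate
32 | β-keto triacid: 31 with all three esters as free acids | O=C1C(C(=O)O)C[C@H]2CC=C(C)[C@@H](C[C@H]3C(=C)CC[C@@H]4[C@]3(C)CCC[C@]4(C)C(=O)O)[C@]2(C(=O)O)CC[C@@H]2[C@@H]1CC2(C)C | intermediate (not isolated)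
33 | keto diacid: C8′ ketone, free acids at C12′ and C19, trans-fused cyclobutane | O=C1CC[C@H]2CC=C(C)[C@@H](C[C@H]3C(=C)CC[C@@H]4[C@]3(C)CCC[C@]4(C)C(=O)O)[C@]2(C(=O)O)CC[C@@H]2[C@@H]1CC2(C)C | intermediate
34 | CNP0330729.1 (C12 R; cyclobutane C1′ R, C9′ S) | C=C1CC[C@H]2CC=C(C)[C@@H](C[C@H]3C(=C)CC[C@@H]4[C@]3(C)CCC[C@]4(C)C(=O)O)[C@]2(C(=O)O)CC[C@@H]2[C@@H]1CC2(C)C | target

Total: 19 steps. Longest linear sequence: 16 steps (steps 1–8, then 12–19); the communate branch (steps 9–11) has 3.

Steps most likely to fail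

1. Step 6. The carbene may undergo 1,2-hydride shift faster than it adds to the trialkyl alkene, the cuprate may be too slow at the methyl-bearing bridgehead, or the catalyst may discriminate the alkene faces poorly. The fallback uses known reactions only. It cannot branch from an intermediate of steps 1–5, because it replaces the whole diazo line; it sets out from purchased 4,4-dimethylcyclopent-2-en-1-one F1 and rejoins the route at 13. Rhodium-catalysed asymmetric conjugate addition of potassium vinyltrifluoroborate ([Rh(cod)Cl]2, BINAP, aqueous dioxane; ligand enantiomer chosen for the S product) would give (S)-3-ethenyl-4,4-dimethylcyclopentan-1-one F2. Claisen formylation (HCO2Et, NaH) at C2, the α-carbon not flanked by the quaternary centre, would give the hydroxymethylidene ketone F3, and deformylative diazo transfer (4-acetamidobenzenesulfonyl azide, Et3N) the diazo ketone F4. Photochemical Wolff rearrangement in t-BuOH (C5 migrates to the carbene carbon and the ketene is trapped as the tert-butyl ester), then KOt-Bu equilibration, would contract the ring to tert-butyl (1S,2R)-2-ethenyl-3,3-dimethylcyclobutane-1-carboxylate F5. Anti-Markovnikov hydroboration–oxidation of the vinyl group (9-BBN; then H2O2, NaOH) would deliver 13.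

2. Step 17. Intermolecular alkylation (oligomers), O-alkylation or return of the γ-iodo ester to the lactone may outrun closure of the strained nine-membered ring. The fallback closes the ring by metathesis; it sets out from 24 and returns at 33. Oxidation of the C6′ alcohol with Dess–Martin periodinane would give the aldehyde F6, and Wittig methylenation at −78 °C (fast enough to avoid C5′ epimerisation) the C5′-vinyl compound F7. Cleavage of the tert-butyl ester as in step 15 would give the acid F8, amide coupling with N,O-dimethylhydroxylamine the N-methoxy-N-methylamide F9, and CH2=CHMgBr the vinyl ketone F10. Ring-closing metathesis with the second-generation Grubbs catalyst RuCl2(=CHPh)(PCy3)(SIMes) at high dilution should give the Z-cyclononenone F11 (only the vinyl and enone alkenes are reactive; the methyl esters are inert). Conjugate reduction with [(Ph3P)CuH]6 would give the saturated ketone F12, and the thiolate demethylation of step 18 converts F12 directly into 33.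

3. Step 10. The C12 alkyl and C13 methyl groups polarise the diene in opposite senses, so regioselectivity may erode, and the diene may polymerise during the long heating. The fallback sets out from 16 and returns at 21. Cycloaddition with maleic anhydride (toluene, 80 °C), whose two alkene carbons carry the same activating group so that no regiochemical question arises, would give the endo anhydride F13 together with its diastereomer of opposite configuration at C12, C4′ and C5′. LiBH(s-Bu)3 (THF, −78 °C) should reduce the less hindered C6′ carbonyl, acidification closes the lactone, and chromatographic separation of the two diastereomeric lactones gives 21.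

Further compounds
F1 | step 6 | 4,4-dimethylcyclopent-2-en-1-one | CC1(C)C=CC(=O)C1
F2 | step 6 | (S)-3-ethenyl-4,4-dimethylcyclopentan-1-one | C=C[C@@H]1CC(=O)CC1(C)C
F3 | step 6 | (S)-3-ethenyl-2-(hydroxymethylidene)-4,4-dimethylcyclopentan-1-one | C=C[C@@H]1C(=CO)C(=O)CC1(C)C
F4 | step 6 | (S)-2-diazo-3-ethenyl-4,4-dimethylcyclopentan-1-one | C=C[C@@H]1C(=[N+]=[N-])C(=O)CC1(C)C
F5 | step 6 | tert-butyl (1S,2R)-2-ethenyl-3,3-dimethylcyclobutane-1-carboxylate | C=C[C@@H]1[C@@H](C(=O)OC(C)(C)C)CC1(C)C
F6 | step 17 | C6′ aldehyde of 24 | O=C[C@H]1CC=C(C)[C@@H](C[C@H]2C(=C)CC[C@@H]3[C@]2(C)CCC[C@]3(C)C(=O)OC)[C@]1(C(=O)OC)CC[C@@H]1[C@@H](C(=O)OC(C)(C)C)CC1(C)C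
F7 | step 17 | C5′-vinyl triester | C=C[C@H]1CC=C(C)[C@@H](C[C@H]2C(=C)CC[C@@H]3[C@]2(C)CCC[C@]3(C)C(=O)OC)[C@]1(C(=O)OC)CC[C@@H]1[C@@H](C(=O)OC(C)(C)C)CC1(C)C
F8 | step 17 | C5′-vinyl C8′ carboxylic acid | C=C[C@H]1CC=C(C)[C@@H](C[C@H]2C(=C)CC[C@@H]3[C@]2(C)CCC[C@]3(C)C(=O)OC)[C@]1(C(=O)OC)CC[C@@H]1[C@@H](C(=O)O)CC1(C)C
F9 | step 17 | C5′-vinyl C8′ N-methoxy-N-methylamide | C=C[C@H]1CC=C(C)[C@@H](C[C@H]2C(=C)CC[C@@H]3[C@]2(C)CCC[C@]3(C)C(=O)OC)[C@]1(C(=O)OC)CC[C@@H]1[C@@H](C(=O)N(C)OC)CC1(C)C
F10 | step 17 | C5′-vinyl C8′ vinyl ketone | C=C[C@H]1CC=C(C)[C@@H](C[C@H]2C(=C)CC[C@@H]3[C@]2(C)CCC[C@]3(C)C(=O)OC)[C@]1(C(=O)OC)CC[C@@H]1[C@@H](C(=O)C=C)CC1(C)C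
F11 | step 17 | (6′Z)-cyclononenone dimethyl ester | O=C1/C=C\[C@H]2CC=C(C)[C@@H](C[C@H]3C(=C)CC[C@@H]4[C@]3(C)CCC[C@]4(C)C(=O)OC)[C@]2(C(=O)OC)CC[C@@H]2[C@@H]1CC2(C)C
F12 | step 17 | C8′ ketone 12′,19-dimethyl ester | O=C1CC[C@H]2CC=C(C)[C@@H](C[C@H]3C(=C)CC[C@@H]4[C@]3(C)CCC[C@]4(C)C(=O)OC)[C@]2(C(=O)OC)CC[C@@H]2[C@@H]1CC2(C)C
F13 | step 10 | endo maleic anhydride adduct of 16 (C12, C4′, C5′ as in 21) | O=C1OC(=O)[C@H]2CC=C(C)[C@@H](C[C@H]3C(=C)CC[C@@H]4[C@]3(C)CCC[C@]4(C)C(=O)OC)[C@@H]12
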